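**Retrosynthetic overview**
- Target 18 is an apigenin unit joined through its C3 to C6 of a (2R,3R)-epiafzelechin unit; it is unveiled from 16 by pivalate cleavage and hydrogenolysis only.
- Key disconnection: flavan C4–C4a. Ring A of the flavan is a phloroglucinol ring whose C6 (bonded to flavone C3) lies para to C8a–O1. In the open precursor 15 the two CH carbons ortho to that oxygen (future C4a and C8) are therefore equivalent, and Friedel–Crafts closure onto the epoxide CH2 can only give the 6-linked flavan.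
- O1–C2 ether: Mitsunobu inversion of the erythro epoxy alcohol 14 (Sharpless kinetic resolution, which fixes both stereocentres) by the symmetric phenol 10.
- Flavone C3–aryl bond: Negishi coupling of 3-iodo-tri-O-benzylapigenin 4 with the arylzinc reagent made from 3,5-bis(benzyloxy)phenol.
- Ring order: the chromone rings come with apigenin; the flavan pyran ring is the only ring formed (step 10).

Key step: step 10

Assumption: the target is drawn without an axial descriptor, so the hindered flavone C3–flavan C6 bond is treated as non-stereogenic and rotamers about it in 16, 17 and 18 count as one compound each.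

**Step 1**
Reactants: 1 apigenin
Product: 2 5,7-bis(benzyloxy)-2-[4-(benzyloxy)phenyl]-4H-chromen-4-one
Conditions: BnBr (excess), K2CO3, DMF, 80 °C
Reagents that add atoms: benzyl bromide, BrCc1ccccc1
Why: Williamson etherification of all three phenols, the hydrogen-bonded 5-OH being the slowest and driven to completion by excess benzyl bromide in hot DMF.

**Step 2**
Reactants: 2 5,7-bis(benzyloxy)-2-[4-(benzyloxy)phenyl]-4H-chromen-4-one
Product: 4 5,7-bis(benzyloxy)-2-[4-(benzyloxy)phenyl]-3-iodo-4H-chromen-4-one, via 3-lithioflavone 3 (not isolated)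
Conditions: LiN(iPr)2 (LDA, commercial solution), THF, −78 °C; then I2, THF, −78 to −40 °C
Reagents that add atoms: iodine, [I][I]
Why: Deprotonation of the flavone at C3 (the vinylic C–H next to the carbonyl, the established site of amide-base metalation of flavones) followed by electrophilic iodination of the lithio species; aryl benzyl ethers are inert to LDA at −78 °C.

**Step 3**
Reactants: 5 3,5-bis(benzyloxy)phenol
Product: 6 [3,5-bis(benzyloxy)phenoxy]tri(propan-2-yl)silane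
Conditions: TIPSCl, imidazole, DMF, rt
Reagents that add atoms: chlorotri(propan-2-yl)silane, CC(C)[Si](Cl)(C(C)C)C(C)C
Why: Silylation of the phenol gives a bulky, poorly coordinating silyl ether that will not direct metalation and shields the two positions beside it.

**Step 4**
Reactants: 6 [3,5-bis(benzyloxy)phenoxy]tri(propan-2-yl)silane; 4 5,7-bis(benzyloxy)-2-[4-(benzyloxy)phenyl]-3-iodo-4H-chromen-4-one
Product: 9 5,7-bis(benzyloxy)-2-[4-(benzyloxy)phenyl]-3-[2,6-bis(benzyloxy)-4-{[tri(propan-2-yl)silyl]oxy}phenyl]-4H-chromen-4-one, via aryllithium 7 (not isolated), via arylzinc chloride 8 (not isolated)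
Conditions: 6 (1.6 equiv), n-BuLi, THF, 0 °C; ZnCl2, THF, 0 °C to rt; then 4, Pd(OAc)2 (5 mol%), SPhos (10 mol%), THF, 60 °C
Reagents that add atoms: none
Why: Directed ortho-metalation at the C–H flanked by the two benzyloxy groups (the kinetic site, since the hindered silyloxy group does not direct), transmetalation to zinc, and Negishi cross-coupling with the 3-iodoflavone under a dialkylbiarylphosphine–palladium catalyst suited to doubly ortho-substituted partners.

**Step 5**
Reactants: 9 5,7-bis(benzyloxy)-2-[4-(benzyloxy)phenyl]-3-[2,6-bis(benzyloxy)-4-{[tri(propan-2-yl)silyl]oxy}phenyl]-4H-chromen-4-one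
Product: 10 5,7-bis(benzyloxy)-2-[4-(benzyloxy)phenyl]-3-[2,6-bis(benzyloxy)-4-hydroxyphenyl]-4H-chromen-4-one
Conditions: Bu4NF, AcOH, THF, 0 °C to rt
Reagents that add atoms: none
Why: Fluoride cleavage of the aryl silyl ether, buffered with acetic acid, frees the single phenol that sits on the local twofold axis of the 2,6-bis(benzyloxy)aryl ring while benzyl ethers and the chromone are untouched.

**Step 6**
Reactants: 11 4-hydroxybenzaldehyde
Product: 12 4-formylphenyl 2,2-dimethylpropanoate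
Conditions: PivCl, Et3N, DMAP (cat.), CH2Cl2, 0 °C to rt
Reagents that add atoms: 2,2-dimethylpropanoyl chloride, CC(C)(C)C(Cl)=O
Why: DMAP-catalysed acylation of the phenol installs the electron-withdrawing, hindered ester that later keeps the benzylic ether carbon from ionising.

**Step 7**
Reactants: 12 4-formylphenyl 2,2-dimethylpropanoate
Product: 13 rac-4-(1-hydroxyprop-2-en-1-yl)phenyl 2,2-dimethylpropanoate
Conditions: CH2=CHMgBr (1.05 equiv), THF, −78 °C; aq. NH4Cl
Reagents that add atoms: vinylmagnesium bromide, C=C[Mg]Br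
Why: Grignard 1,2-addition to the aldehyde, which at −78 °C is far more electrophilic than the hindered pivalate; the carbinol centre is formed racemic and is resolved in step 8.

**Step 8**
Reactants: 13 rac-4-(1-hydroxyprop-2-en-1-yl)phenyl 2,2-dimethylpropanoate
Product: 14 4-[(S)-hydroxy[(2R)-oxiran-2-yl]methyl]phenyl 2,2-dimethylpropanoate
Conditions: Ti(OiPr)4 (0.2 equiv), L-(+)-DIPT (0.24 equiv), TBHP (0.45 equiv), 4 Å MS, CH2Cl2, −20 °C
Reagents that add atoms: tert-butyl hydroperoxide, CC(C)(C)OO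
Why: Sharpless kinetic resolution, in which the titanium–L-(+)-tartrate catalyst epoxidises the (R)-enantiomer of 13 much faster than the (S)-enantiomer and delivers oxygen to the alkene face that gives the erythro epoxy alcohol, so the new oxirane centre (R) is set by the catalyst and the carbinol centre is fixed by the resolution (the same carbon is named S in 14 only because the oxirane carbon now outranks the aryl group), while substoichiometric TBHP keeps the conversion below one half and (S)-13 is left behind and separated.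

**Step 9**
Reactants: 10 5,7-bis(benzyloxy)-2-[4-(benzyloxy)phenyl]-3-[2,6-bis(benzyloxy)-4-hydroxyphenyl]-4H-chromen-4-one; 14 4-[(S)-hydroxy[(2R)-oxiran-2-yl]methyl]phenyl 2,2-dimethylpropanoate
Product: 15 4-[(R)-{3,5-bis(benzyloxy)-4-[5,7-bis(benzyloxy)-2-[4-(benzyloxy)phenyl]-4-oxo-4H-chromen-3-yl]phenoxy}[(2R)-oxiran-2-yl]methyl]phenyl 2,2-dimethylpropanoate
Conditions: PPh3, DIAD, toluene, 0 °C to rt
Reagents that add atoms: none
Why: Mitsunobu etherification in which the phenoxide displaces the alkoxyphosphonium of 14 by SN2 with inversion at the benzylic carbinol (S to R), ionisation being disfavoured by the electron-poor aryl ring and the adjacent oxirane, while the oxirane stereocentre is untouched.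

**Step 10**
Reactants: 15 4-[(R)-{3,5-bis(benzyloxy)-4-[5,7-bis(benzyloxy)-2-[4-(benzyloxy)phenyl]-4-oxo-4H-chromen-3-yl]phenoxy}[(2R)-oxiran-2-yl]methyl]phenyl 2,2-dimethylpropanoate
Product: 16 4-[(2R,3R)-5,7-bis(benzyloxy)-6-{5,7-bis(benzyloxy)-2-[4-(benzyloxy)phenyl]-4-oxo-4H-chromen-3-yl}-3-hydroxy-3,4-dihydro-2H-chromen-2-yl]phenyl 2,2-dimethylpropanoate
Conditions: AuCl3 (5 mol%), AgOTf (15 mol%), ClCH2CH2Cl, 0 °C to rt
Reagents that add atoms: none
Why: Cationic trivalent gold (AuCl3 activated by AgOTf) binds the oxirane oxygen of 15 as an oxophilic Lewis acid and weakens the terminal CH2–O bond, and the aryl carbon ortho to the ether oxygen (also ortho and para to the two benzyloxy groups) attacks that CH2 in an SN2-like Friedel–Crafts alkylation, after which rearomatisation and protonation of the gold alkoxide release the 3-ol and the catalyst. The closest known reaction type is the Lewis acid-catalysed epoxide–arene cyclisation of aryl glycidyl-type ethers to chroman-3-ols. The pyran ring closes in the 6-endo-tet mode and the bond formed is C4–C4a. No new stereocentre arises, since C2 is the untouched benzylic ether carbon and C3 is the oxirane CH whose C–O bond is not broken, so the (R,R) pair of 15 becomes the 2R,3R cis pair of 16. Which ortho carbon attacks needs no control, because the two CH positions beside the ether oxygen are related by the local twofold symmetry of the 2,6-bis(benzyloxy)aryl ring and either one gives the C6-linked flavan; 6-endo over 5-exo attack is secured by the unhindered terminal oxirane carbon and the triply oxygen-activated arene carbon, and survival of the benzylic C2–O bond by the electron-poor 4-(pivaloyloxy)phenyl group.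

**Step 11**
Reactants: 16 4-[(2R,3R)-5,7-bis(benzyloxy)-6-{5,7-bis(benzyloxy)-2-[4-(benzyloxy)phenyl]-4-oxo-4H-chromen-3-yl}-3-hydroxy-3,4-dihydro-2H-chromen-2-yl]phenyl 2,2-dimethylpropanoate
Product: 17 5,7-bis(benzyloxy)-2-[4-(benzyloxy)phenyl]-3-[(2R,3R)-5,7-bis(benzyloxy)-3-hydroxy-2-(4-hydroxyphenyl)-3,4-dihydro-2H-chromen-6-yl]-4H-chromen-4-one
Conditions: K2CO3, MeOH–THF, 0 °C; neutral aqueous work-up
Reagents that add atoms: none
Why: Base-mediated methanolysis (transesterification) of the aryl pivalate, run cold and worked up promptly so that the freed 4-hydroxyphenyl phenoxide has little time to open the pyran ring through a quinone methide; benzyl ethers, the chromone and both stereocentres are unaffected.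

**Step 12**
Reactants: 17 5,7-bis(benzyloxy)-2-[4-(benzyloxy)phenyl]-3-[(2R,3R)-5,7-bis(benzyloxy)-3-hydroxy-2-(4-hydroxyphenyl)-3,4-dihydro-2H-chromen-6-yl]-4H-chromen-4-one
Product: 18 5,7-dihydroxy-2-(4-hydroxyphenyl)-3-[(2R,3R)-3,5,7-trihydroxy-2-(4-hydroxyphenyl)-3,4-dihydro-2H-chromen-6-yl]-4H-chromen-4-one
Conditions: H2 (1 atm), Pd(OH)2/C, THF–MeOH, rt
Reagents that add atoms: none
Why: Hydrogenolysis of the five aryl benzyl ethers under neutral conditions; the tetrasubstituted chromone double bond and the benzylic C2–O1 bond of the flavan should not be reduced at one atmosphere and room temperature, and no stereocentre is touched.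

**Compound list**
1 | apigenin, 5,7-dihydroxy-2-(4-hydroxyphenyl)-4H-chromen-4-one | O=c1cc(-c2ccc(O)cc2)oc2cc(O)cc(O)c12 | starting material
2 | 5,7-bis(benzyloxy)-2-[4-(benzyloxy)phenyl]-4H-chromen-4-one | O=c1cc(-c2ccc(OCc3ccccc3)cc2)oc2cc(OCc3ccccc3)cc(OCc3ccccc3)c12 | intermediate
3 | {5,7-bis(benzyloxy)-2-[4-(benzyloxy)phenyl]-4-oxo-4H-chromen-3-yl}lithium | O=c1c([Li])c(-c2ccc(OCc3ccccc3)cc2)oc2cc(OCc3ccccc3)cc(OCc3ccccc3)c12 | intermediate
4 | 5,7-bis(benzyloxy)-2-[4-(benzyloxy)phenyl]-3-iodo-4H-chromen-4-one | O=c1c(I)c(-c2ccc(OCc3ccccc3)cc2)oc2cc(OCc3ccccc3)cc(OCc3ccccc3)c12 | intermediate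
5 | 3,5-bis(benzyloxy)phenol | Oc1cc(OCc2ccccc2)cc(OCc2ccccc2)c1 | starting material
6 | [3,5-bis(benzyloxy)phenoxy]tri(propan-2-yl)silane | CC(C)[Si](Oc1cc(OCc2ccccc2)cc(OCc2ccccc2)c1)(C(C)C)C(C)C | intermediate
7 | [2,6-bis(benzyloxy)-4-{[tri(propan-2-yl)silyl]oxy}phenyl]lithium | [Li]c1c(OCc2ccccc2)cc(O[Si](C(C)C)(C(C)C)C(C)C)cc1OCc1ccccc1 | intermediate
8 | [2,6-bis(benzyloxy)-4-{[tri(propan-2-yl)silyl]oxy}phenyl]zinc chloride | Cl[Zn]c1c(OCc2ccccc2)cc(O[Si](C(C)C)(C(C)C)C(C)C)cc1OCc1ccccc1 | intermediate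
9 | 5,7-bis(benzyloxy)-2-[4-(benzyloxy)phenyl]-3-[2,6-bis(benzyloxy)-4-{[tri(propan-2-yl)silyl]oxy}phenyl]-4H-chromen-4-one | O=c1c(-c2c(OCc3ccccc3)cc(O[Si](C(C)C)(C(C)C)C(C)C)cc2OCc2ccccc2)c(-c2ccc(OCc3ccccc3)cc2)oc2cc(OCc3ccccc3)cc(OCc3ccccc3)c12 | intermediate
10 | 5,7-bis(benzyloxy)-2-[4-(benzyloxy)phenyl]-3-[2,6-bis(benzyloxy)-4-hydroxyphenyl]-4H-chromen-4-one | O=c1c(-c2c(OCc3ccccc3)cc(O)cc2OCc2ccccc2)c(-c2ccc(OCc3ccccc3)cc2)oc2cc(OCc3ccccc3)cc(OCc3ccccc3)c12 | intermediate
11 | 4-hydroxybenzaldehyde | O=Cc1ccc(O)cc1 | starting material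
12 | 4-formylphenyl 2,2-dimethylpropanoate | CC(C)(C)C(=O)Oc1ccc(C=O)cc1 | intermediate
13 | rac-4-(1-hydroxyprop-2-en-1-yl)phenyl 2,2-dimethylpropanoate | CC(C)(C)C(=O)Oc1ccc(C(O)C=C)cc1 | intermediate
14 | 4-[(S)-hydroxy[(2R)-oxiran-2-yl]methyl]phenyl 2,2-dimethylpropanoate | O[C@@H](c1ccc(OC(=O)C(C)(C)C)cc1)[C@H]1CO1 | intermediate
15 | 4-[(R)-{3,5-bis(benzyloxy)-4-[5,7-bis(benzyloxy)-2-[4-(benzyloxy)phenyl]-4-oxo-4H-chromen-3-yl]phenoxy}[(2R)-oxiran-2-yl]methyl]phenyl 2,2-dimethylpropanoate | O=c1c(-c2c(OCc3ccccc3)cc(O[C@H](c3ccc(OC(=O)C(C)(C)C)cc3)[C@H]3CO3)cc2OCc2ccccc2)c(-c2ccc(OCc3ccccc3)cc2)oc2cc(OCc3ccccc3)cc(OCc3ccccc3)c12 | intermediate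
16 | 4-[(2R,3R)-5,7-bis(benzyloxy)-6-{5,7-bis(benzyloxy)-2-[4-(benzyloxy)phenyl]-4-oxo-4H-chromen-3-yl}-3-hydroxy-3,4-dihydro-2H-chromen-2-yl]phenyl 2,2-dimethylpropanoate | O=c1c(-c2c(OCc3ccccc3)cc3c(c2OCc2ccccc2)C[C@@H](O)[C@@H](c2ccc(OC(=O)C(C)(C)C)cc2)O3)c(-c2ccc(OCc3ccccc3)cc2)oc2cc(OCc3ccccc3)cc(OCc3ccccc3)c12 | intermediate
17 | 5,7-bis(benzyloxy)-2-[4-(benzyloxy)phenyl]-3-[(2R,3R)-5,7-bis(benzyloxy)-3-hydroxy-2-(4-hydroxyphenyl)-3,4-dihydro-2H-chromen-6-yl]-4H-chromen-4-one | O=c1c(-c2c(OCc3ccccc3)cc3c(c2OCc2ccccc2)C[C@@H](O)[C@@H](c2ccc(O)cc2)O3)c(-c2ccc(OCc3ccccc3)cc2)oc2cc(OCc3ccccc3)cc(OCc3ccccc3)c12 | intermediate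
18 | 5,7-dihydroxy-2-(4-hydroxyphenyl)-3-[(2R,3R)-3,5,7-trihydroxy-2-(4-hydroxyphenyl)-3,4-dihydro-2H-chromen-6-yl]-4H-chromen-4-one (CNP0222954.1) | O=c1c(-c2c(O)cc3c(c2O)C[C@@H](O)[C@@H](c2ccc(O)cc2)O3)c(-c2ccc(O)cc2)oc2cc(O)cc(O)c12 | target

**Totals**
Total step count: 12. Longest linear sequence: 8 steps (steps 1, 2, 4, 5, 9, 10, 11, 12 from apigenin).

**Steps most likely to fail**

Step 10 (key cyclisation). The chromone carbonyl and its neighbouring benzyloxy groups may sequester the gold/silver Lewis acid, and the bulky flavone para to the ether oxygen may slow the closure. Meinwald rearrangement of the activated epoxide or heterolysis of the benzylic C2–O bond could then outrun the Friedel–Crafts step. The fallback closes the pyran ring before the flavone is attached, with an iodine atom keeping the twofold symmetry of the aryl ring. It sets out from aryllithium 7 (made from 6 as in step 4), which is quenched with I2 (THF, −78 °C) to give [3,5-bis(benzyloxy)-4-iodophenoxy]tri(propan-2-yl)silane F1. Bu4NF/AcOH then gives 3,5-bis(benzyloxy)-4-iodophenol F2, and Mitsunobu reaction with 14 (PPh3, DIAD) gives the (R,R)-configured iodoaryl oxiranylmethyl ether F3. AuCl3/AgOTf cyclisation of this chromone-free substrate, which sits close to the known examples, should give the (2R,3R)-6-iodoflavan-3-ol F4. Lithio flavone 3 (from 2 as in step 2) is transmetalated with ZnCl2 to flavon-3-ylzinc chloride F5. Negishi coupling of F4 with an excess of F5 (Pd(OAc)2, SPhos, THF, 60 °C; the free alcohol is carried as its zinc alkoxide) rejoins the route at 16.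

Step 4 (metalation and hindered Negishi coupling). Transmetalation and reductive elimination at a junction flanked by four ortho substituents may be so slow that protodezincation of 8 and reduction of 4 take over. The fallback builds the chromone ring onto the aryl group by the deoxybenzoin route instead of joining two finished ring systems. It sets out from aryllithium 7, which opens oxirane (THF, −78 to 0 °C) to give 2-[2,6-bis(benzyloxy)-4-{[tri(propan-2-yl)silyl]oxy}phenyl]ethan-1-ol F6. TEMPO/PhI(OAc)2 in MeCN–H2O oxidises this to the arylacetic acid F7. Its mixed anhydride with (CF3CO)2O acylates commercial 1,3,5-tris(benzyloxy)benzene (Friedel–Crafts, CH2Cl2, 0 °C to rt) to give the 2,4,6-tris(benzyloxy)phenyl ketone F8. MgBr2·OEt2 removes the one benzyl group that chelates with the ketone and gives the 2-hydroxy deoxybenzoin F9. 4-(Benzyloxy)benzoyl chloride in pyridine gives the O-aroyl ester F10, and Baker–Venkataraman acyl transfer (LiN(SiMe3)2, THF, −20 °C) gives the 1,3-diketone F11. Cyclodehydration (p-TsOH, toluene, 60 °C) closes the chromone and returns to the route at 9.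

Step 9 (Mitsunobu etherification). Opening of the terminal epoxide of 14 by the phenoxide or the hydrazide anion, or elimination from the alkoxyphosphonium, may consume 14 before the benzylic carbon is displaced. The fallback carries the C3 oxygen and C4 through the etherification as a chiral-pool acetonide and makes the epoxide afterwards. 4-Iodophenyl pivalate undergoes iodine–magnesium exchange (iPrMgCl·LiCl, THF, −20 °C) to 4-(pivaloyloxy)phenylmagnesium chloride F12. This adds to (R)-2,3-O-isopropylideneglyceraldehyde with Felkin–Anh (anti) preference to give, after separation from the syn epimer, 4-[(S)-[(4R)-2,2-dimethyl-1,3-dioxolan-4-yl](hydroxy)methyl]phenyl 2,2-dimethylpropanoate F13. The fallback then sets out from phenol 10, whose Mitsunobu reaction with F13 (PPh3, DIAD) gives with inversion the (R)-aryl ether acetonide F14. Aqueous AcOH (40 °C) gives the (2R,3R)-1,2-diol F15, and TsCl/Et3N with catalytic Bu2SnO gives the primary tosylate F16. NaH (THF, 0 °C) closes the oxirane with retention at the secondary carbinol carbon and returns to the route at 15.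

**Further compounds**
F1 | step 10 | [3,5-bis(benzyloxy)-4-iodophenoxy]tri(propan-2-yl)silane | CC(C)[Si](Oc1cc(OCc2ccccc2)c(I)c(OCc2ccccc2)c1)(C(C)C)C(C)C
F2 | step 10 | 3,5-bis(benzyloxy)-4-iodophenol | Oc1cc(OCc2ccccc2)c(I)c(OCc2ccccc2)c1
F3 | step 10 | 4-[(R)-[3,5-bis(benzyloxy)-4-iodophenoxy][(2R)-oxiran-2-yl]methyl]phenyl 2,2-dimethylpropanoate | Ic1c(OCc2ccccc2)cc(O[C@H](c2ccc(OC(=O)C(C)(C)C)cc2)[C@H]2CO2)cc1OCc1ccccc1
F4 | step 10 | 4-[(2R,3R)-5,7-bis(benzyloxy)-3-hydroxy-6-iodo-3,4-dihydro-2H-chromen-2-yl]phenyl 2,2-dimethylpropanoate | Ic1c(OCc2ccccc2)cc2c(c1OCc1ccccc1)C[C@@H](O)[C@@H](c1ccc(OC(=O)C(C)(C)C)cc1)O2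
F5 | step 10 | {5,7-bis(benzyloxy)-2-[4-(benzyloxy)phenyl]-4-oxo-4H-chromen-3-yl}zinc chloride | O=c1c([Zn]Cl)c(-c2ccc(OCc3ccccc3)cc2)oc2cc(OCc3ccccc3)cc(OCc3ccccc3)c12
F6 | step 4 | 2-[2,6-bis(benzyloxy)-4-{[tri(propan-2-yl)silyl]oxy}phenyl]ethan-1-ol | OCCc1c(OCc2ccccc2)cc(O[Si](C(C)C)(C(C)C)C(C)C)cc1OCc1ccccc1
F7 | step 4 | [2,6-bis(benzyloxy)-4-{[tri(propan-2-yl)silyl]oxy}phenyl]acetic acid | OC(=O)Cc1c(OCc2ccccc2)cc(O[Si](C(C)C)(C(C)C)C(C)C)cc1OCc1ccccc1
F8 | step 4 | 2-[2,6-bis(benzyloxy)-4-{[tri(propan-2-yl)silyl]oxy}phenyl]-1-[2,4,6-tris(benzyloxy)phenyl]ethan-1-one | O=C(Cc1c(OCc2ccccc2)cc(O[Si](C(C)C)(C(C)C)C(C)C)cc1OCc1ccccc1)c1c(OCc2ccccc2)cc(OCc2ccccc2)cc1OCc1ccccc1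
F9 | step 4 | 1-[2,4-bis(benzyloxy)-6-hydroxyphenyl]-2-[2,6-bis(benzyloxy)-4-{[tri(propan-2-yl)silyl]oxy}phenyl]ethan-1-one | O=C(Cc1c(OCc2ccccc2)cc(O[Si](C(C)C)(C(C)C)C(C)C)cc1OCc1ccccc1)c1c(O)cc(OCc2ccccc2)cc1OCc1ccccc1
F10 | step 4 | 3,5-bis(benzyloxy)-2-{[2,6-bis(benzyloxy)-4-{[tri(propan-2-yl)silyl]oxy}phenyl]acetyl}phenyl 4-(benzyloxy)benzoate | O=C(Oc1cc(OCc2ccccc2)cc(OCc2ccccc2)c1C(=O)Cc1c(OCc2ccccc2)cc(O[Si](C(C)C)(C(C)C)C(C)C)cc1OCc1ccccc1)c1ccc(OCc2ccccc2)cc1
F11 | step 4 | 1-[2,4-bis(benzyloxy)-6-hydroxyphenyl]-3-[4-(benzyloxy)phenyl]-2-[2,6-bis(benzyloxy)-4-{[tri(propan-2-yl)silyl]oxy}phenyl]propane-1,3-dione | O=C(c1ccc(OCc2ccccc2)cc1)C(C(=O)c1c(O)cc(OCc2ccccc2)cc1OCc1ccccc1)c1c(OCc2ccccc2)cc(O[Si](C(C)C)(C(C)C)C(C)C)cc1OCc1ccccc1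
F12 | step 9 | 4-(pivaloyloxy)phenylmagnesium chloride | CC(C)(C)C(=O)Oc1ccc([Mg]Cl)cc1
F13 | step 9 | 4-[(S)-[(4R)-2,2-dimethyl-1,3-dioxolan-4-yl](hydroxy)methyl]phenyl 2,2-dimethylpropanoate | O[C@@H](c1ccc(OC(=O)C(C)(C)C)cc1)[C@H]1COC(C)(C)O1
F14 | step 9 | 4-[(R)-{3,5-bis(benzyloxy)-4-[5,7-bis(benzyloxy)-2-[4-(benzyloxy)phenyl]-4-oxo-4H-chromen-3-yl]phenoxy}[(4R)-2,2-dimethyl-1,3-dioxolan-4-yl]methyl]phenyl 2,2-dimethylpropanoate | O=c1c(-c2c(OCc3ccccc3)cc(O[C@H](c3ccc(OC(=O)C(C)(C)C)cc3)[C@H]3COC(C)(C)O3)cc2OCc2ccccc2)c(-c2ccc(OCc3ccccc3)cc2)oc2cc(OCc3ccccc3)cc(OCc3ccccc3)c12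
F15 | step 9 | 4-[(1R,2R)-1-{3,5-bis(benzyloxy)-4-[5,7-bis(benzyloxy)-2-[4-(benzyloxy)phenyl]-4-oxo-4H-chromen-3-yl]phenoxy}-2,3-dihydroxypropyl]phenyl 2,2-dimethylpropanoate | O=c1c(-c2c(OCc3ccccc3)cc(O[C@H](c3ccc(OC(=O)C(C)(C)C)cc3)[C@H](O)CO)cc2OCc2ccccc2)c(-c2ccc(OCc3ccccc3)cc2)oc2cc(OCc3ccccc3)cc(OCc3ccccc3)c12
F16 | step 9 | 4-[(1R,2R)-1-{3,5-bis(benzyloxy)-4-[5,7-bis(benzyloxy)-2-[4-(benzyloxy)phenyl]-4-oxo-4H-chromen-3-yl]phenoxy}-2-hydroxy-3-{[(4-methylphenyl)sulfonyl]oxy}propyl]phenyl 2,2-dimethylpropanoate | O=c1c(-c2c(OCc3ccccc3)cc(O[C@H](c3ccc(OC(=O)C(C)(C)C)cc3)[C@H](O)COS(=O)(=O)c3ccc(C)cc3)cc2OCc2ccccc2)c(-c2ccc(OCc3ccccc3)cc2)oc2cc(OCc3ccccc3)cc(OCc3ccccc3)c12
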